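The quinone ring is disconnected at C5–C6 and C1–C2, with the C1 oxygen first replaced by a formyl group. The feature exploited is the 1,3-relation of the C2 methoxy and the C4 oxygen on the six-membered ring, which maps onto a ketene-acetal silyloxydiene. C1 also lies between C2 and the heptadecyl-bearing C6. One thermal [4+2] addition of diene 6 to the linear C20 ynal 11 makes both bonds and closes the only ring. After loss of methanol and silicon it gives benzaldehyde 14 with all four substituents in place. Dakin oxidation and mild oxidation of the hydroquinone finish the route.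

Key step: step 6

Remark: the target has no stereocentre and no stereogenic double bond. It is achiral, so no enantiomer has to be chosen and no step needs facial control. Ring numbering used throughout: C1 (C=O between OMe and chain), C2 (OMe), C3 (H), C4 (C=O), C5 (H), C6 (heptadecyl).

Step 1
Reactants: 1 acetyl chloride; 2 1,1-dichloroethene
Product: 4 4,4-dichlorobut-3-en-2-one, via 4,4,4-trichlorobutan-2-one 3 (not isolated)
Conditions: AlCl3 (1.1 equiv), CH2Cl2, 0 °C to rt; ice/aq. HCl; then steam distillation
Reagents that add atoms: none
Why: Aliphatic Friedel–Crafts acylation: the acylium ion adds to the CH2 end of 2 to give the chlorine-stabilised cation, chloride capture gives 3, and its acidic α-protons allow E1cB loss of HCl during steam distillation to the conjugated ketone 4.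

Step 2
Reactants: 4 4,4-dichlorobut-3-en-2-one
Product: 5 4,4-dimethoxybut-3-en-2-one
Conditions: NaOMe (2.1 equiv), MeOH, 0 °C to reflux; filter; distil
Reagents that add atoms: sodium methoxide, [Na+].[O-]C
Why: Two successive addition–elimination substitutions at the β-carbon (vinylic substitution, as on a vinylogous acid chloride) replace both chlorides by methoxide, and any ortho ester from a third addition should revert to 5 on distillation.

Step 3
Reactants: 5 4,4-dimethoxybut-3-en-2-one
Product: 6 1,1-dimethoxy-3-(trimethylsilyloxy)buta-1,3-diene
Conditions: TMSCl, Et3N, ZnCl2 (cat.), toluene, 40 °C; pentane, filter under Ar; distil under reduced pressure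
Reagents that add atoms: chlorotrimethylsilane, C[Si](C)(C)Cl
Why: Amine-mediated enol silylation of a methyl ketone, the standard entry to 2-silyloxydienes from enones: only the methyl group can enolise, so a single diene can form, and distillation frees it from zinc salts that would misdirect the cycloaddition.

Step 4
Reactants: 7 octadecanal
Product: 8 1,1-dibromononadec-1-ene
Conditions: CBr4, PPh3, CH2Cl2, 0 °C; hexane, filter through silica
Reagents that add atoms: carbon tetrabromide, BrC(Br)(Br)Br
Why: First stage of the Corey–Fuchs homologation: the ylide Ph3P=CBr2 formed from CBr4 and PPh3 olefinates the unhindered aldehyde in a Wittig reaction.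

Step 5
Reactants: 8 1,1-dibromononadec-1-ene
Product: 11 icos-2-ynal, via lithium nonadec-1-ynide 9 (not isolated), via lithium 1-(dimethylamino)icos-2-yn-1-olate 10 (not isolated)
Conditions: n-BuLi (2.1 equiv), THF, −78 to 0 °C; DMF, −78 °C to rt; reverse quench into cold 10% aq. KH2PO4/MTBE
Reagents that add atoms: N,N-dimethylformamide, CN(C)C=O
Why: Second stage of the Corey–Fuchs sequence: bromine–lithium exchange, α-elimination with 1,2-hydride shift (Fritsch–Buttenberg–Wiechell type) and deprotonation give acetylide 9, DMF formylates it through the stable adduct 10, and the buffered reverse quench protonates the released amine before it can add to the ynal.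

Step 6
Reactants: 6 1,1-dimethoxy-3-(trimethylsilyloxy)buta-1,3-diene; 11 icos-2-ynal
Product: 14 2-heptadecyl-4-hydroxy-6-methoxybenzaldehyde, via dimethoxycyclohexadiene cycloadduct 12 (not isolated), via aryl trimethylsilyl ether 13 (not isolated)
Conditions: 6 (2.5 equiv), toluene, 100 °C, sealed tube, Ar, base-washed glass, no Lewis acid; then 1 M HCl, THF, rt
Reagents that add atoms: none
Why: This is a thermal normal-electron-demand Diels–Alder reaction that runs in a strongly asynchronous way: the CH2 terminus of 6, which collects the push of both acetal oxygens and of the silyloxy group, bonds first to the alkyne carbon β to the formyl group (C5–C6), and the ketene-acetal carbon then closes onto the α-carbon (C1–C2). The single ring is closed in the intermolecular [4+2] mode, four carbons from 6 and two from 11, to give 1,4-cyclohexadiene 12. Adduct 12 aromatises by expelling one methanol from the acetal carbon together with a C5 proton that is γ to the enal and therefore acidic, and dilute acid then cleaves silyl ether 13, so C2 keeps a single OMe and C4 ends as the free phenol of 14. The closest known reaction type is the Diels–Alder aromatisation of 1,1-dialkoxy-3-silyloxydienes with β-alkyl acetylenic carbonyl dienophiles, which gives 6-alkyl-4-hydroxy-2-methoxyaryl carbonyl compounds. No stereocentre is formed; the step needs regioselectivity, secured by matching the largest HOMO coefficient (diene CH2) with the largest LUMO coefficient (β-carbon of the ynal), so that the heptadecyl group ends up on C6 and the formyl group on C1. It also needs chemoselectivity for C≡C over C=O, secured by excluding Lewis and Brønsted acids, without which hetero-Diels–Alder or aldol-type attack on the aldehyde is slow, and by an excess of 6 to cover what the liberated methanol consumes.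

Step 7
Reactants: 14 2-heptadecyl-4-hydroxy-6-methoxybenzaldehyde
Product: 16 2-heptadecyl-6-methoxybenzene-1,4-diol, via aryl formate 15 (not isolated)
Conditions: 30% aq. H2O2 (1.2 equiv), NaOH (2.2 equiv), degassed THF–H2O, 0 °C to rt, Ar; aq. Na2SO3, then 1 M HCl
Reagents that add atoms: hydrogen peroxide, OO
Why: Dakin oxidation: hydroperoxide adds to the formyl carbon, the aryl group, made electron-rich by the para phenoxide and the ortho methoxy group, migrates to oxygen, and formate 15 is saponified in the same flask, while any material that air oxidises further is already 17 and does no harm.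

Step 8
Reactants: 16 2-heptadecyl-6-methoxybenzene-1,4-diol
Product: 17 2-heptadecyl-6-methoxycyclohexa-2,5-diene-1,4-dione (target)
Conditions: Ag2O (2 equiv), Na2SO4, Et2O–CH2Cl2, rt, dark; filter through Celite
Reagents that add atoms: none
Why: Two-electron dehydrogenation of a hydroquinone to the para-quinone with silver(I) oxide, a classical neutral and anhydrous method that leaves the vinylogous-ester methoxy group and the saturated chain untouched.

Compound list
1 | acetyl chloride | CC(=O)Cl | starting material
2 | 1,1-dichloroethene | C=C(Cl)Cl | starting material
3 | 4,4,4-trichlorobutan-2-one | CC(=O)CC(Cl)(Cl)Cl | intermediate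
4 | 4,4-dichlorobut-3-en-2-one | CC(=O)C=C(Cl)Cl | intermediate
5 | 4,4-dimethoxybut-3-en-2-one | CC(=O)C=C(OC)OC | intermediate
6 | 1,1-dimethoxy-3-(trimethylsilyloxy)buta-1,3-diene | COC(OC)=CC(=C)O[Si](C)(C)C | intermediate
7 | octadecanal | CCCCCCCCCCCCCCCCCC=O | starting material
8 | 1,1-dibromononadec-1-ene | CCCCCCCCCCCCCCCCCC=C(Br)Br | intermediate
9 | lithium nonadec-1-ynide | CCCCCCCCCCCCCCCCCC#C[Li] | intermediate
10 | lithium 1-(dimethylamino)icos-2-yn-1-olate (racemic, transient) | CCCCCCCCCCCCCCCCCC#CC(O[Li])N(C)C | intermediate
11 | icos-2-ynal | CCCCCCCCCCCCCCCCCC#CC=O | intermediate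
12 | 2-heptadecyl-6,6-dimethoxy-4-(trimethylsilyloxy)cyclohexa-1,4-diene-1-carbaldehyde | CCCCCCCCCCCCCCCCCC1=C(C=O)C(OC)(OC)C=C(O[Si](C)(C)C)C1 | intermediate
13 | 2-heptadecyl-6-methoxy-4-(trimethylsilyloxy)benzaldehyde | CCCCCCCCCCCCCCCCCc1cc(O[Si](C)(C)C)cc(OC)c1C=O | intermediate
14 | 2-heptadecyl-4-hydroxy-6-methoxybenzaldehyde | CCCCCCCCCCCCCCCCCc1cc(O)cc(OC)c1C=O | intermediate
15 | 2-heptadecyl-4-hydroxy-6-methoxyphenyl formate | CCCCCCCCCCCCCCCCCc1cc(O)cc(OC)c1OC=O | intermediate
16 | 2-heptadecyl-6-methoxybenzene-1,4-diol | CCCCCCCCCCCCCCCCCc1cc(O)cc(OC)c1O | intermediate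
17 | 2-heptadecyl-6-methoxycyclohexa-2,5-diene-1,4-dione (2-heptadecyl-6-methoxy-1,4-benzoquinone, achiral) | CCCCCCCCCCCCCCCCCC1=CC(=O)C=C(OC)C1=O | target

Total step count: 8. Longest linear sequence: 6 steps (1, 2, 3, 6, 7, 8). The ynal branch (steps 4 and 5) joins at step 6.

Steps most likely to fail

Step 6.
- **Risk:** The very nucleophilic diene may attack the formyl carbon by hetero-Diels–Alder or aldol-type addition. The diene may also decay thermally, or the ynal may oligomerise, faster than addition to the β-alkylated triple bond.
- **Fallback:** It sets out from 8 and comes back at 17.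
  - Treating 8 with n-BuLi as in step 5 and quenching acetylide 9 with methyl chloroformate should give methyl icos-2-ynoate F1. This compound has no carbonyl group open to hetero-cycloaddition and tolerates heating neat with 6 at about 140 °C.
  - Acid work-up should then give methyl 2-heptadecyl-4-hydroxy-6-methoxybenzoate F2.
  - Hydrolysis with KOH in hot aqueous ethylene glycol should give 2-heptadecyl-4-hydroxy-6-methoxybenzoic acid F3.
  - As an electron-rich para-hydroxy acid, F3 should undergo protodecarboxylation on heating to 3-heptadecyl-5-methoxyphenol F4.
  - Teuber oxidation of F4 with Fremy's salt in acetone–phosphate buffer attacks the free position para to the hydroxyl, between methoxy and chain. It should give 17 directly, so steps 7 and 8 are not needed.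

Step 7.
- **Risk:** The electron-rich hydroquinone may be over-oxidised in alkaline peroxide, by oxidation to the quinone followed by its epoxidation or ring degradation. Peroxide addition may be slow at a formyl group that is flanked on both sides and deactivated by the phenoxide. The waxy substrate may also dissolve poorly.
- **Fallback:** It sets out from 14 and comes back at 17.
  - O-Methylation (MeI, K2CO3, acetone) should give 2-heptadecyl-4,6-dimethoxybenzaldehyde F5.
  - Baeyer–Villiger oxidation with mCPBA in CH2Cl2, without base, should give 2-heptadecyl-4,6-dimethoxyphenyl formate F6.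
  - Methanolysis (K2CO3, MeOH) should give 2-heptadecyl-4,6-dimethoxyphenol F7.
  - Oxidative demethylation of this para-methoxyphenol with ceric ammonium nitrate in aqueous MeCN should give 17. A free hydroquinone then never meets alkaline peroxide.

Step 5.
- **Risk:** The released dimethylamine may add in conjugate fashion to the ynal while the adduct collapses. Bromine–lithium exchange and rearrangement may also stay incomplete because the long-chain dibromide dissolves poorly in cold THF.
- **Fallback:** It sets out from 8 and comes back at 11.
  - Acetylide 9, made as before, is quenched with paraformaldehyde to give icos-2-yn-1-ol F8.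
  - F8 is purified and then oxidised with activated MnO2 (or Dess–Martin periodinane) in CH2Cl2 to 11, with no amine present at any stage.

Further compounds
F1 | step 6 | methyl icos-2-ynoate | CCCCCCCCCCCCCCCCCC#CC(=O)OC
F2 | step 6 | methyl 2-heptadecyl-4-hydroxy-6-methoxybenzoate | CCCCCCCCCCCCCCCCCc1cc(O)cc(OC)c1C(=O)OC
F3 | step 6 | 2-heptadecyl-4-hydroxy-6-methoxybenzoic acid | CCCCCCCCCCCCCCCCCc1cc(O)cc(OC)c1C(=O)O
F4 | step 6 | 3-heptadecyl-5-methoxyphenol | CCCCCCCCCCCCCCCCCc1cc(O)cc(OC)c1
F5 | step 7 | 2-heptadecyl-4,6-dimethoxybenzaldehyde | CCCCCCCCCCCCCCCCCc1cc(OC)cc(OC)c1C=O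
F6 | step 7 | 2-heptadecyl-4,6-dimethoxyphenyl formate | CCCCCCCCCCCCCCCCCc1cc(OC)cc(OC)c1OC=O
F7 | step 7 | 2-heptadecyl-4,6-dimethoxyphenol | CCCCCCCCCCCCCCCCCc1cc(OC)cc(OC)c1O
F8 | step 5 | icos-2-yn-1-ol | CCCCCCCCCCCCCCCCCC#CCO
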